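## Structural features

The target is a single ten-membered carbocycle, numbered here C1 (CHOAc next to the C2=C3 alkene), C2, C3 (methyl), C4, C5, C6, C7 (CO2H), C8, C9 (CHOAc) and C10 (CH-iPr). It carries two trisubstituted, ring-cis double bonds: C2=C3 (Z) and C6=C7, which is E by the CIP rules because the carboxyl group on C7 outranks C8, and which is conjugated to the free acid. Three contiguous stereocentres, C9 (R), C10 (S) and C1 (R), form a triad in which the two acetoxy groups are trans to each other across C10 (a 1,3-anti diol) and the isopropyl group is cis to the C1 acetate and trans to the C9 acetate. The fragile points are the allylic C1 acetate (ionisation, SN2' displacement), the C9 acetate, which a base can expel after γ-deprotonation of the enoate at C8, and the medium ring, in which transannular reactions are close at hand. The real difficulty is the ring itself: direct closure of a ten-membered ring is opposed by entropy and transannular strain, and it would have to deliver two cis trisubstituted alkenes of defined geometry next to a triad that epimerises and eliminates easily. The plan exploits that C1 and C7 face each other 1,5 across the ring (through C10, C9, C8) and that C6=C7 is an enoate. A transannular C1–C7 bond turns the ring into a bicyclo[5.3.0]decene (cyclopentane C1, C10, C9, C8, C7; cycloheptene C1 to C7) in which a C1 alkoxide, the C1–C7 bond and a leaving group on C6 form a Grob array. Fragmentation of that array returns the C1 ketone and the C6=C7 enoate and releases the ring without ever closing it.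

## Logic of the disconnections

23 ⇒ 22. The alkyl–oxygen bond of a 2-(trimethylsilyl)ethyl ester is cut last. The acid is then unmasked by fluoride, the only reagent class that spares both acetates and the allylic C1 centre; the forward step must be non-hydrolytic.

22 ⇒ 21 ⇒ 19. The two acetyl C–O bonds are cut to the 1,3-anti diol 21, and the C1–H bond is cut to the β-hydroxy enone 19. This removes the C1 stereocentre and lets the C9 hydroxyl of 19 direct the hydride. The forward reduction must deliver hydride intramolecularly and in the 1,2-sense only.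

19 ⇒ 18. The C9 O–Si bond is re-formed in the retrosynthetic sense. The silyl ether is needed because a free C9 hydroxyl could not survive the basic key step (retro-aldol of the β-alkoxide of the C1 ketone). The forward desilylation must be acidic, since basic fluoride would also cleave the ester.

18 ⇒ 16 (key). The C1–C7 bond is reconnected and a mesylate is placed on C6. The ten-membered ring becomes a five–seven bicycle that is built by ordinary small-ring chemistry, and C6=C7 becomes two sp3 centres whose relative configuration encodes the alkene geometry. The demand is stereoelectronic: the C6–O bond must be anti-periplanar to C1–C7, with C7–C8 gauche to C6–C5. Only a cis-fused bicycle can meet that demand, because in a trans-fused one C7–C8 is equatorial on the seven-membered ring and anti to C5, which leads to the ring-trans alkene. 16 is therefore cis-fused, with the mesylate trans to the ester on the seven-membered ring.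

16 ⇒ 15 ⇒ 14 ⇒ 13. The S–O bond and then a temporary C6 O–Si bond are cut, and the C2=C3 double bond is cut by ring-closing metathesis. The bicycle becomes a cyclopentane with two alkenyl arms, and the cis geometry of C2=C3 follows from the ring size. The demand is that the two arms stand cis on the cyclopentane.

13 ⇒ 11 + 12. The C1–C2 bond is cut to a ketone and a vinyl nucleophile. The forward addition must be non-basic (the C10–H is enolisable, the C9 silyloxy group is β) and must enter anti to the ester, that is cis to the C6 arm.

11 ⇒ 10 ⇒ 7 + 8. The C6–C7 bond is cut by an aldol disconnection to a cyclic β-keto ester and an unsaturated aldehyde. The forward step must set the C6/C7 relative configuration (C6 oxygen syn to the ester in the C1–C7–C6–C5 zigzag) through a closed, chelated transition state. It must also hold the adduct against retro-aldol cleavage, which is why the adduct is silylated at once.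

7 ⇒ 6 ⇒ 5. The ester alkoxy group is exchanged, and the C1–C7 bond of the cyclopentanone is cut by a Dieckmann disconnection to an open-chain ester imide. The imide serves as the acylating agent, so the auxiliary leaves in the ring-forming step. The same C1–C7 bond that this step makes is the one the key step later breaks.

5 ⇒ 4 ⇒ 1 + 2. The O–Si bond and then the C9–C10 bond are cut by an Evans syn-aldol disconnection. Both permanent stereocentres of the ring, apart from C1, come from one reagent-controlled step on commercial materials. The syn adduct becomes the trans C9/C10 pair on the cyclopentane.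

## Other disconnections considered

Alternative 1: The cut is C1–C10. In the forward sense, tin–lithium exchange on the thirteen-membered α-stannyl diallyl ether A1 gives an allylic α-oxy carbanion at C1. A [2,3]-sigmatropic (Wittig–Still) shift through the 2-methylallyl ether forms C1–C10, breaks the ether C–O bond and contracts the ring to the ten-membered alcohol A2, which bears an isopropenyl group on C10.
- In its favour: the ring is reached by contraction of a larger, more easily closed ring; the C1–C10 bond and both flanking stereocentres arise in one concerted step; C1 arrives as the carbinol.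
- Against it: A1 needs a configurationally defined stannyl carbinol ether, three alkenes of fixed geometry and a macrocyclic ether closure. The transfer of chirality to C1 and C10 depends on which conformer of a medium-ring transition state reacts, and a [1,2]-shift competes. A2 would still need chemoselective hydrogenation of the isopropenyl group next to two ring alkenes, and a two-stage oxidation of the C7 carbinol after removal of its ether.
- Comparison: on avoiding a direct ten-membered closure the two plans are equal. On the oxidation level at C1 and on stereocentres made in the key step (two against none), A2 is the better. The chosen plan is better on the C7 oxidation level and the C6=C7 geometry, which it settles inside the key step, and probably on step count once A1 and the later adjustments are counted.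

Alternative 2: The cuts are C1–C2 and C3–C4, with propyne A4 supplying C2, C3 and the methyl group. In the forward sense, zerovalent nickel (Ni(cod)2) couples the aldehyde of the open-chain alkylzinc iodide A3 with A4 to an oxanickelacycle. The tethered alkylzinc transfers C4 to nickel, and reductive elimination closes the ring to the allylic alcohol A5.
- In its favour: it is the most convergent plan. Two C–C bonds, the ring, the cis C2=C3 geometry (syn addition across the alkyne) and the C1 carbinol would arise in one step from a chain that aldol chemistry assembles quickly. The enoate is already in place.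
- Against it: the two ends of one chain must capture an external alkyne against the strain and entropy of a ten-membered ring. Direct alkyl transfer to the aldehyde, reduction and oligomerisation compete. The regiochemistry of alkyne insertion and the C1 selectivity rest on C10 within a macrocyclic transition state. The alkylzinc must coexist with an α-branched β-alkoxy aldehyde that epimerises and eliminates easily.
- Comparison: on step economy and on reaching C1 at the alcohol level, A5 is the better. On the enoate the two are equal. The chosen plan is better on mechanistic security, since it releases the ring from a bicycle along a fixed stereoelectronic path instead of forming it in a three-component macrocyclisation without close analogy.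

Alternative 3: The cut is C4–C5. In the forward sense, the dianion of the C7-alkylated acetoacetate A6 (NaH, then BuLi) attacks the (Z)-allylic chloride at C4 with its terminal carbon C5 under high dilution and closes the ring to the β-keto ester A7.
- In its favour: the regiochemistry of acetoacetate dianions is reliable; all three stereocentres and the C2=C3 geometry are fixed in the open chain; there is no bicyclic detour; C1 is already a protected carbinol.
- Against it: this is a direct closure of the least favourable ring size by alkylation, with dimerisation, SN2' attack and O-alkylation as competitors. The C6 ketone of A7 must afterwards be converted into the C6=C7 enoate with separate control of geometry, and C1 must be set by an additional acyclic stereocontrolled step.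
- Comparison: on C1 (no ketone reduction on the ring) A7 is the equal or the better. The chosen plan is better on the ring-forming event (fragmentation against closure) and on the enoate geometry. The step counts are likely similar.

Key step: step 11

Remark on the chemistry: the atoms keep the ring numbering of the target in all intermediates. Because a trans ring fusion cannot place C7–C8 gauche to C5 while the mesylate is anti to C1–C7, the fragmentation precursor 16 is made cis-fused (C1 S, C6 R, C7 S), with the mesylate trans to the ester on the seven-membered ring.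

## Route

Step 1
Reactants: 1 (S)-4-benzyl-3-(3-methylbutanoyl)oxazolidin-2-one; 2 methyl 4-oxobutanoate
Product: 4 methyl (4R,5S)-5-[(S)-4-benzyl-2-oxooxazolidine-3-carbonyl]-4-hydroxy-6-methylheptanoate, via boron enolate 3 (not isolated)
Conditions: Bu2BOTf, i-Pr2NEt, CH2Cl2, −78 to 0 °C; 2, −78 to 0 °C; pH 7 buffer (NaH2PO4/Na2HPO4), MeOH, H2O2, 0 °C
Reagents that add atoms: none
Why: Evans syn-aldol: the (Z)-boron enolate 3 adds to 2 through a Zimmerman–Traxler chair in which the benzyl group of the auxiliary shields one enolate face, which sets C10 (S) and C9 (R) together as the syn pair that becomes the trans pair on the later ring. The γ-hydroxy ester is kept cold and neutral and is silylated at once to forestall lactonisation.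

Step 2
Reactants: 4 methyl (4R,5S)-5-[(S)-4-benzyl-2-oxooxazolidine-3-carbonyl]-4-hydroxy-6-methylheptanoate
Product: 5 methyl (4R,5S)-5-[(S)-4-benzyl-2-oxooxazolidine-3-carbonyl]-4-[(tert-butyldimethylsilyl)oxy]-6-methylheptanoate
Conditions: t-BuMe2SiOTf, 2,6-lutidine, CH2Cl2, −78 to 0 °C
Reagents that add atoms: tert-butyldimethylsilyl trifluoromethanesulfonate, CC(C)(C)[Si](C)(C)OS(=O)(=O)C(F)(F)F
Why: Silylation with a silyl triflate and a hindered pyridine base protects the hindered secondary alcohol quickly and without acid or strong base; the ether blocks lactone formation and retro-aldol cleavage in the base-mediated ring closure that follows.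

Step 3
Reactants: 5 methyl (4R,5S)-5-[(S)-4-benzyl-2-oxooxazolidine-3-carbonyl]-4-[(tert-butyldimethylsilyl)oxy]-6-methylheptanoate
Product: 6 methyl (3S,4R)-4-[(tert-butyldimethylsilyl)oxy]-2-oxo-3-(propan-2-yl)cyclopentane-1-carboxylate
Conditions: NaN(SiMe3)2 (2.1 equiv), THF, −78 to −20 °C; sat. aq NH4Cl
Reagents that add atoms: none
Why: Dieckmann-type ring closure: the ester enolate at C7 attacks the exocyclic imide carbonyl C1 (5-exo-trig) and the tetrahedral intermediate expels the oxazolidinone anion, so the auxiliary leaves in the ring-forming step. The imide α-proton at C10 is sterically shielded, and the product rests as its β-keto ester enolate until the quench, which protects C10 and the C9 silyloxy group from epimerisation and β-elimination; C7 forms as an epimer/enol mixture, which is of no consequence.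

Step 4
Reactants: 6 methyl (3S,4R)-4-[(tert-butyldimethylsilyl)oxy]-2-oxo-3-(propan-2-yl)cyclopentane-1-carboxylate
Product: 7 2-(trimethylsilyl)ethyl (3S,4R)-4-[(tert-butyldimethylsilyl)oxy]-2-oxo-3-(propan-2-yl)cyclopentane-1-carboxylate
Conditions: Me3SiCH2CH2OH, DMAP (cat.), toluene, reflux (−MeOH)
Reagents that add atoms: 2-(trimethylsilyl)ethanol, C[Si](C)(C)CCO
Why: Transesterification of a β-keto ester, which exchanges its alkoxy group far more readily than a simple ester (DMAP catalysis, acylketene pathway), driven by distilling out methanol. The 2-(trimethylsilyl)ethyl ester is chosen because fluoride can cleave it at the end without touching the acetates.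

Step 5
Reactants: 7 2-(trimethylsilyl)ethyl (3S,4R)-4-[(tert-butyldimethylsilyl)oxy]-2-oxo-3-(propan-2-yl)cyclopentane-1-carboxylate; 8 4-methylpent-4-enal
Product: 10 2-(trimethylsilyl)ethyl (1S,3S,4R)-4-[(tert-butyldimethylsilyl)oxy]-1-[(1R)-1-hydroxy-4-methylpent-4-en-1-yl]-2-oxo-3-(propan-2-yl)cyclopentane-1-carboxylate, via titanium enolate 9 (not isolated)
Conditions: TiCl4, Et3N, CH2Cl2, −78 °C; then 8, −78 °C; sat. aq NH4Cl at −78 °C
Reagents that add atoms: none
Why: Titanium enolate aldol addition after soft enolisation: the chelated enolate 9 adds to 8 through a Zimmerman–Traxler chair with the aldehyde chain equatorial, which places the C6 oxygen syn to the ester in the C1–C7–C6–C5 zigzag (C6 R, C7 S); the aldehyde should approach the face away from the C10 isopropyl group, which flanks the titanium-bearing oxygen. The strong Ti–O bonds of the chelated aldolate and the cold quench hold back the retro-aldol reaction to which such quaternary adducts are prone.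

Step 6
Reactants: 10 2-(trimethylsilyl)ethyl (1S,3S,4R)-4-[(tert-butyldimethylsilyl)oxy]-1-[(1R)-1-hydroxy-4-methylpent-4-en-1-yl]-2-oxo-3-(propan-2-yl)cyclopentane-1-carboxylate
Product: 11 2-(trimethylsilyl)ethyl (1S,3S,4R)-4-[(tert-butyldimethylsilyl)oxy]-1-[(1R)-4-methyl-1-[(triethylsilyl)oxy]pent-4-en-1-yl]-2-oxo-3-(propan-2-yl)cyclopentane-1-carboxylate
Conditions: Et3SiOTf, 2,6-lutidine, CH2Cl2, −78 °C
Reagents that add atoms: triethylsilyl trifluoromethanesulfonate, CC[Si](CC)(CC)OS(=O)(=O)C(F)(F)F
Why: Cold, non-basic silylation caps the β-hydroxy ketone before any alkoxide can form, which shuts off retro-aldol cleavage in step 7 and removes the C6 oxygen as a chelating site. Triethylsilyl is chosen so that it can later be removed in the presence of the C9 tert-butyldimethylsilyl ether.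

Step 7
Reactants: 11 2-(trimethylsilyl)ethyl (1S,3S,4R)-4-[(tert-butyldimethylsilyl)oxy]-1-[(1R)-4-methyl-1-[(triethylsilyl)oxy]pent-4-en-1-yl]-2-oxo-3-(propan-2-yl)cyclopentane-1-carboxylate; 12 vinylmagnesium bromide
Product: 13 2-(trimethylsilyl)ethyl (1S,2S,3S,4R)-4-[(tert-butyldimethylsilyl)oxy]-2-ethenyl-2-hydroxy-1-[(1R)-4-methyl-1-[(triethylsilyl)oxy]pent-4-en-1-yl]-3-(propan-2-yl)cyclopentane-1-carboxylate
Conditions: CeCl3, 12, THF, −78 °C; sat. aq NH4Cl at −78 °C
Reagents that add atoms: none
Why: 1,2-Addition of the organocerium reagent formed from 12 and CeCl3, whose low basicity spares the enolisable C10–H, the β-silyloxy group at C9 and the ester. The vinyl group should enter anti to the C10 isopropyl group and anti to the ester, which the oxophilic metal holds in a chelate with the ketone, so that C2 ends up cis to the C6 arm (C1 S); the metal alkoxide is quenched cold so that C1–C7 cannot cleave by retro-aldol reaction.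

Step 8
Reactants: 13 2-(trimethylsilyl)ethyl (1S,2S,3S,4R)-4-[(tert-butyldimethylsilyl)oxy]-2-ethenyl-2-hydroxy-1-[(1R)-4-methyl-1-[(triethylsilyl)oxy]pent-4-en-1-yl]-3-(propan-2-yl)cyclopentane-1-carboxylate
Product: 14 2-(trimethylsilyl)ethyl (2R,3S,3aS,8R,8aS)-2-[(tert-butyldimethylsilyl)oxy]-3a-hydroxy-5-methyl-3-(propan-2-yl)-8-[(triethylsilyl)oxy]-1,2,3,3a,6,7,8,8a-octahydroazulene-8a-carboxylate (cis-fused)
Conditions: second-generation Grubbs catalyst [RuCl2(=CHPh)(H2IMes)(PCy3)] (5 mol %), toluene, 80 °C
Reagents that add atoms: none
Why: Ring-closing metathesis: the catalyst loads on the monosubstituted vinyl group and closes onto the 1,1-disubstituted alkene to a trisubstituted cycloheptene with loss of ethene. Within a seven-membered ring C2=C3 can only be cis, and because C2 and C6 stand on the same face the bicycle is cis-fused.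

Step 9
Reactants: 14 2-(trimethylsilyl)ethyl (2R,3S,3aS,8R,8aS)-2-[(tert-butyldimethylsilyl)oxy]-3a-hydroxy-5-methyl-3-(propan-2-yl)-8-[(triethylsilyl)oxy]-1,2,3,3a,6,7,8,8a-octahydroazulene-8a-carboxylate
Product: 15 2-(trimethylsilyl)ethyl (2R,3S,3aS,8R,8aS)-2-[(tert-butyldimethylsilyl)oxy]-3a,8-dihydroxy-5-methyl-3-(propan-2-yl)-1,2,3,3a,6,7,8,8a-octahydroazulene-8a-carboxylate
Conditions: PPTS (cat.), MeOH–CH2Cl2, 0 °C
Reagents that add atoms: none
Why: Mild acid-catalysed methanolysis removes the secondary triethylsilyl ether much faster than the tert-butyldimethylsilyl ether at C9. The buffered acid is too weak to ionise the tertiary allylic alcohol or to cleave the silylethyl ester.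

Step 10
Reactants: 15 2-(trimethylsilyl)ethyl (2R,3S,3aS,8R,8aS)-2-[(tert-butyldimethylsilyl)oxy]-3a,8-dihydroxy-5-methyl-3-(propan-2-yl)-1,2,3,3a,6,7,8,8a-octahydroazulene-8a-carboxylate
Product: 16 2-(trimethylsilyl)ethyl (2R,3S,3aS,8R,8aS)-2-[(tert-butyldimethylsilyl)oxy]-3a-hydroxy-8-(methanesulfonyloxy)-5-methyl-3-(propan-2-yl)-1,2,3,3a,6,7,8,8a-octahydroazulene-8a-carboxylate (cis-fused; in target numbering 1S,6R,7S,9R,10S; mesylate trans to the ester on the seven-membered ring)
Conditions: MsCl, Et3N, CH2Cl2, −20 °C
Reagents that add atoms: methanesulfonyl chloride, CS(=O)(=O)Cl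
Why: Sulfonylation through sulfene reaches the hindered secondary C6 hydroxyl but not the tertiary C1 hydroxyl at low temperature. Triethylamine is too weak a base to start the fragmentation.

Step 11
Reactants: 16 2-(trimethylsilyl)ethyl (2R,3S,3aS,8R,8aS)-2-[(tert-butyldimethylsilyl)oxy]-3a-hydroxy-8-(methanesulfonyloxy)-5-methyl-3-(propan-2-yl)-1,2,3,3a,6,7,8,8a-octahydroazulene-8a-carboxylate
Product: 18 2-(trimethylsilyl)ethyl (2Z,6E,9R,10S)-9-[(tert-butyldimethylsilyl)oxy]-3-methyl-1-oxo-10-(propan-2-yl)cyclodeca-2,6-diene-7-carboxylate (target numbering), via potassium alkoxide 17 (not isolated)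
Conditions: KH (1.0 equiv), THF, 0 °C; pH 7 buffer (NaH2PO4/Na2HPO4)
Reagents that add atoms: none
Why: Grob fragmentation of a cyclic 1,3-diol monosulfonate: KH deprotonates the tertiary C1 hydroxyl irreversibly to the alkoxide 17, whose oxygen lone pair pushes into C1–C7 while that σ bond donates into the anti-periplanar C6–O σ* orbital, so that C1=O and C6=C7 form and methanesulfonate leaves in one six-electron event. The ten-membered ring is not closed by bond formation but unveiled by scission of the zero-atom bridge C1–C7 of the bicyclo[5.3.0]decene, so neither the entropy of a cyclisation nor transannular strain in a closing transition state has to be paid. No stereocentre is created: C1, C6 and C7 become trigonal, and C9 and C10 lie outside the reacting array and are carried through. The selectivity that matters is the geometry of C6=C7: in the reacting conformer the mesylate is equatorial on the seven-membered ring and anti to C1–C7, and because the ring fusion is cis the C7–C8 bond can be axial and gauche to C6–C5, which puts C5 and C8 on the same side of the new double bond (ring-cis, E), whereas a trans-fused isomer would hold C7–C8 anti to C5 and could only give the ring-trans alkene. Should C1–C7 break ahead of C6–O, the ester enolate is born with its p orbital aligned with the C6–O bond and expels mesylate (E1cB) before the ring relaxes, which leads to the same isomer. The C2=C3 double bond keeps the cis geometry it acquired in the seven-membered ring and ends up conjugated to the new ketone. With exactly one equivalent of KH no strong base outlasts the fragmentation, so the C10–H is not removed and the C9 silyloxy group is not eliminated; O-alkylation at C6 to an oxetane is the competing path and is disfavoured by the alignment for fragmentation.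

Step 12
Reactants: 18 2-(trimethylsilyl)ethyl (2Z,6E,9R,10S)-9-[(tert-butyldimethylsilyl)oxy]-3-methyl-1-oxo-10-(propan-2-yl)cyclodeca-2,6-diene-7-carboxylate
Product: 19 2-(trimethylsilyl)ethyl (2Z,6E,9R,10S)-9-hydroxy-3-methyl-1-oxo-10-(propan-2-yl)cyclodeca-2,6-diene-7-carboxylate
Conditions: HF·pyridine, pyridine, THF, 0 °C to rt
Reagents that add atoms: none
Why: Buffered HF·pyridine cleaves the secondary silyl ether under weakly acidic conditions, under which the β-hydroxy ketone neither cleaves by retro-aldol reaction nor eliminates. A basic fluoride source would also attack the silylethyl ester.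

Step 13
Reactants: 19 2-(trimethylsilyl)ethyl (2Z,6E,9R,10S)-9-hydroxy-3-methyl-1-oxo-10-(propan-2-yl)cyclodeca-2,6-diene-7-carboxylate
Product: 21 2-(trimethylsilyl)ethyl (1R,2Z,6E,9R,10S)-1,9-dihydroxy-3-methyl-10-(propan-2-yl)cyclodeca-2,6-diene-7-carboxylate, via alkoxyborohydride 20 (not isolated)
Conditions: Me4NBH(OAc)3, MeCN–AcOH (1:1), −30 to −20 °C; aq NaHCO3
Reagents that add atoms: none
Why: Evans–Saksena hydroxyl-directed reduction: the C9 hydroxyl exchanges for acetate on boron (20) and the hydride is delivered intramolecularly to the carbonyl face on the side of that oxygen, so that the new C1 hydroxyl is trans to the C9 hydroxyl (1,3-anti, C1 R). The reagent leaves the enoate alone and attacks the enone only in the 1,2-sense because the delivery is intramolecular.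

Step 14
Reactants: 21 2-(trimethylsilyl)ethyl (1R,2Z,6E,9R,10S)-1,9-dihydroxy-3-methyl-10-(propan-2-yl)cyclodeca-2,6-diene-7-carboxylate
Product: 22 2-(trimethylsilyl)ethyl (1R,2Z,6E,9R,10S)-1,9-diacetoxy-3-methyl-10-(propan-2-yl)cyclodeca-2,6-diene-7-carboxylate
Conditions: Ac2O, DMAP, pyridine, CH2Cl2, rt
Reagents that add atoms: acetic anhydride, CC(=O)OC(C)=O
Why: Acylation under nucleophilic catalysis by DMAP esterifies both secondary hydroxyls, including the hindered ones that flank C10. No stereocentre is at risk because neither carbinol carbon carries an acidifying group.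

Step 15
Reactants: 22 2-(trimethylsilyl)ethyl (1R,2Z,6E,9R,10S)-1,9-diacetoxy-3-methyl-10-(propan-2-yl)cyclodeca-2,6-diene-7-carboxylate
Product: 23 (1R,2Z,6E,9R,10S)-1,9-diacetoxy-3-methyl-10-(propan-2-yl)cyclodeca-2,6-diene-7-carboxylic acid (target numbering)
Conditions: TASF [(Me2N)3S+ Me3SiF2−], DMF, 0 °C to rt; cold 0.1 M HCl
Reagents that add atoms: none
Why: Fluoride attacks the silicon of the 2-(trimethylsilyl)ethyl ester and triggers β-elimination to ethene, fluorotrimethylsilane and the carboxylate. The anhydrous, weakly basic fluoride source should leave both acetates, the allylic C1 centre and the alkene geometries untouched, and mild acidification gives the acid.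

## Compound list

1 | (S)-4-benzyl-3-(3-methylbutanoyl)oxazolidin-2-one | CC(C)CC(=O)N1[C@@H](Cc2ccccc2)COC1=O | starting material
2 | methyl 4-oxobutanoate | COC(=O)CCC=O | starting material
3 | (S)-4-benzyl-3-[(Z)-1-(dibutylboranyloxy)-3-methylbut-1-en-1-yl]oxazolidin-2-one (boron enolate) | CC(C)/C=C(\OB(CCCC)CCCC)N1[C@@H](Cc2ccccc2)COC1=O | intermediate (not isolated)
4 | methyl (4R,5S)-5-[(S)-4-benzyl-2-oxooxazolidine-3-carbonyl]-4-hydroxy-6-methylheptanoate | COC(=O)CC[C@@H](O)[C@@H](C(=O)N1[C@@H](Cc2ccccc2)COC1=O)C(C)C | intermediate
5 | methyl (4R,5S)-5-[(S)-4-benzyl-2-oxooxazolidine-3-carbonyl]-4-[(tert-butyldimethylsilyl)oxy]-6-methylheptanoate | COC(=O)CC[C@@H](O[Si](C)(C)C(C)(C)C)[C@@H](C(=O)N1[C@@H](Cc2ccccc2)COC1=O)C(C)C | intermediate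
6 | methyl (3S,4R)-4-[(tert-butyldimethylsilyl)oxy]-2-oxo-3-(propan-2-yl)cyclopentane-1-carboxylate (C1 epimers and enol) | COC(=O)C1C[C@@H](O[Si](C)(C)C(C)(C)C)[C@H](C(C)C)C1=O | intermediate
7 | 2-(trimethylsilyl)ethyl (3S,4R)-4-[(tert-butyldimethylsilyl)oxy]-2-oxo-3-(propan-2-yl)cyclopentane-1-carboxylate (C1 epimers and enol) | C[Si](C)(C)CCOC(=O)C1C[C@@H](O[Si](C)(C)C(C)(C)C)[C@H](C(C)C)C1=O | intermediate
8 | 4-methylpent-4-enal | CC(=C)CCC=O | starting material
9 | trichlorotitanium enolate of 7 | Cl[Ti](Cl)(Cl)OC1=C(C(=O)OCC[Si](C)(C)C)C[C@@H](O[Si](C)(C)C(C)(C)C)[C@@H]1C(C)C | intermediate (not isolated)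
10 | 2-(trimethylsilyl)ethyl (1S,3S,4R)-4-[(tert-butyldimethylsilyl)oxy]-1-[(1R)-1-hydroxy-4-methylpent-4-en-1-yl]-2-oxo-3-(propan-2-yl)cyclopentane-1-carboxylate | CC(=C)CC[C@@H](O)[C@@]1(C(=O)OCC[Si](C)(C)C)C[C@@H](O[Si](C)(C)C(C)(C)C)[C@H](C(C)C)C1=O | intermediate
11 | 2-(trimethylsilyl)ethyl (1S,3S,4R)-4-[(tert-butyldimethylsilyl)oxy]-1-[(1R)-4-methyl-1-[(triethylsilyl)oxy]pent-4-en-1-yl]-2-oxo-3-(propan-2-yl)cyclopentane-1-carboxylate | CC(=C)CC[C@@H](O[Si](CC)(CC)CC)[C@@]1(C(=O)OCC[Si](C)(C)C)C[C@@H](O[Si](C)(C)C(C)(C)C)[C@H](C(C)C)C1=O | intermediate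
12 | vinylmagnesium bromide | C=C[Mg]Br | starting material
13 | 2-(trimethylsilyl)ethyl (1S,2S,3S,4R)-4-[(tert-butyldimethylsilyl)oxy]-2-ethenyl-2-hydroxy-1-[(1R)-4-methyl-1-[(triethylsilyl)oxy]pent-4-en-1-yl]-3-(propan-2-yl)cyclopentane-1-carboxylate | CC(=C)CC[C@@H](O[Si](CC)(CC)CC)[C@@]1(C(=O)OCC[Si](C)(C)C)C[C@@H](O[Si](C)(C)C(C)(C)C)[C@H](C(C)C)[C@@]1(O)C=C | intermediate
14 | 2-(trimethylsilyl)ethyl (2R,3S,3aS,8R,8aS)-2-[(tert-butyldimethylsilyl)oxy]-3a-hydroxy-5-methyl-3-(propan-2-yl)-8-[(triethylsilyl)oxy]-1,2,3,3a,6,7,8,8a-octahydroazulene-8a-carboxylate (cis-fused) | CC[Si](CC)(CC)O[C@@H]1CCC(C)=C[C@]2(O)[C@@H](C(C)C)[C@H](O[Si](C)(C)C(C)(C)C)C[C@]12C(=O)OCC[Si](C)(C)C | intermediate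
15 | 2-(trimethylsilyl)ethyl (2R,3S,3aS,8R,8aS)-2-[(tert-butyldimethylsilyl)oxy]-3a,8-dihydroxy-5-methyl-3-(propan-2-yl)-1,2,3,3a,6,7,8,8a-octahydroazulene-8a-carboxylate (cis-fused) | O[C@@H]1CCC(C)=C[C@]2(O)[C@@H](C(C)C)[C@H](O[Si](C)(C)C(C)(C)C)C[C@]12C(=O)OCC[Si](C)(C)C | intermediate
16 | 2-(trimethylsilyl)ethyl (2R,3S,3aS,8R,8aS)-2-[(tert-butyldimethylsilyl)oxy]-3a-hydroxy-8-(methanesulfonyloxy)-5-methyl-3-(propan-2-yl)-1,2,3,3a,6,7,8,8a-octahydroazulene-8a-carboxylate (cis-fused; hydroxyl, ester and isopropyl on one face, silyloxy and mesylate on the other) | CS(=O)(=O)O[C@@H]1CCC(C)=C[C@]2(O)[C@@H](C(C)C)[C@H](O[Si](C)(C)C(C)(C)C)C[C@]12C(=O)OCC[Si](C)(C)C | intermediate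
17 | potassium alkoxide of 16 | CS(=O)(=O)O[C@@H]1CCC(C)=C[C@]2([O-])[C@@H](C(C)C)[C@H](O[Si](C)(C)C(C)(C)C)C[C@]12C(=O)OCC[Si](C)(C)C.[K+] | intermediate (not isolated)
18 | 2-(trimethylsilyl)ethyl (2Z,6E,9R,10S)-9-[(tert-butyldimethylsilyl)oxy]-3-methyl-1-oxo-10-(propan-2-yl)cyclodeca-2,6-diene-7-carboxylate (target numbering) | O=C1/C=C(/C)CC/C=C(/C(=O)OCC[Si](C)(C)C)C[C@@H](O[Si](C)(C)C(C)(C)C)[C@@H]1C(C)C | intermediate
19 | 2-(trimethylsilyl)ethyl (2Z,6E,9R,10S)-9-hydroxy-3-methyl-1-oxo-10-(propan-2-yl)cyclodeca-2,6-diene-7-carboxylate | O=C1/C=C(/C)CC/C=C(/C(=O)OCC[Si](C)(C)C)C[C@@H](O)[C@@H]1C(C)C | intermediate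
20 | tetramethylammonium diacetoxy(hydrido)borate bound through the C9 oxygen of 19 | O=C1/C=C(/C)CC/C=C(/C(=O)OCC[Si](C)(C)C)C[C@@H](O[BH-](OC(C)=O)OC(C)=O)[C@@H]1C(C)C.C[N+](C)(C)C | intermediate (not isolated)
21 | 2-(trimethylsilyl)ethyl (1R,2Z,6E,9R,10S)-1,9-dihydroxy-3-methyl-10-(propan-2-yl)cyclodeca-2,6-diene-7-carboxylate | O[C@@H]1/C=C(/C)CC/C=C(/C(=O)OCC[Si](C)(C)C)C[C@@H](O)[C@@H]1C(C)C | intermediate
22 | 2-(trimethylsilyl)ethyl (1R,2Z,6E,9R,10S)-1,9-diacetoxy-3-methyl-10-(propan-2-yl)cyclodeca-2,6-diene-7-carboxylate | CC(=O)O[C@@H]1/C=C(/C)CC/C=C(/C(=O)OCC[Si](C)(C)C)C[C@@H](OC(C)=O)[C@@H]1C(C)C | intermediate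
23 | (1R,2Z,6E,9R,10S)-1,9-diacetoxy-3-methyl-10-(propan-2-yl)cyclodeca-2,6-diene-7-carboxylic acid (target numbering) | CC(=O)O[C@@H]1/C=C(/C)CC/C=C(/C(=O)O)C[C@@H](OC(C)=O)[C@@H]1C(C)C | target

## Step count and least certain steps

Total: 15 steps. Longest linear sequence: 15 steps (1 to 23); 2, 8 and 12 enter as commercial building blocks.

Step 11 (key step). Most likely to go wrong is a loss of the stereospecific course. If the seven-membered ring does not populate the conformer with the equatorial mesylate, the alkoxide may alkylate C6 to an oxetane, or C1–C7 may cleave and the enolate relax before it eliminates, which erodes the alkene geometry. Lingering alkoxide may also start β-elimination of the C9 silyloxy group. The fallback sets out from 15 and returns at 18, and it decouples ring release from alkene formation. The C6 hydroxyl of 15 is oxidised with Dess–Martin periodinane to the C6 ketone F1. Its tertiary β-hydroxyl then undergoes base-catalysed retro-aldol ring expansion (DBU, CH2Cl2), driven by the stabilised β-keto ester enolate, to the ten-membered diketo ester F2. NaH and PhNTf2 convert the chelated sodium enolate into the (Z)-enol triflate F3, with the triflate cis to the ester. Palladium-catalysed formate reduction (Pd(OAc)2, PPh3, Bu3N, HCO2H, DMF) replaces the triflate by hydrogen with retention and gives 18.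

Step 7. Most likely to go wrong is poor facial selectivity. The C6 arm is the bulkier substituent on C7, so attack syn to the ester and anti to the arm may compete, and that would lead to a trans-fused bicycle that cannot give the ring-cis alkene. The fallback sets out from 7 and returns at 14, and it closes the seven-membered ring by intramolecular C1–C2 bond formation, which can only deliver C2 from the face of the tether. Propargyl alcohol is carbometallated with MeMgBr and catalytic CuI, and iodination gives (Z)-3-iodo-2-methylprop-2-en-1-ol F4. CBr4/PPh3 gives the allylic bromide F5, LiCH2CN the nitrile F6, and i-Bu2AlH followed by dilute HCl the aldehyde (Z)-5-iodo-4-methylpent-4-enal F7. F7 replaces 8 in the titanium aldol with 7 and gives the iodo aldol F8, and silylation gives the triethylsilyl ether F9. A Nozaki–Hiyama–Kishi cyclisation (CrCl2, catalytic NiCl2, DMF) then adds the (Z)-alkenylchromium to the C1 ketone and gives the cis-fused 14.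

Step 5. Most likely to go wrong is reversal of the addition (retro-aldol cleavage of the quaternary adduct during reaction or quench), Lewis-acid-induced cyclisation of the unsaturated aldehyde, or erosion of the C6/C7 selectivity if an open transition state competes. The fallback sets out from 7 and returns at 10, and it generates the enolate reductively under neutral conditions. 7 is brominated at C7 with N-bromosuccinimide to the α-bromo keto ester F10. SmI2 (2 equiv, THF, −78 °C) in the presence of 8 gives a chelated trivalent samarium enolate (Reformatsky-type aldol), which should add through the same closed transition state and hold the aldolate firmly until the quench.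

Step 13. Most likely to go wrong is delivery of hydride to the wrong carbonyl face, or sluggish delivery, because the conformation of the ten-membered ring may keep the boron-bound C9 oxygen from reaching C1 in the arrangement that gives the anti diol. The fallback sets out from 18 and returns at 21, and it replaces substrate-directed delivery by reagent control. Corey–Bakshi–Shibata reduction of 18 (oxazaborolidine catalyst, catecholborane, toluene, −78 °C) gives the C1 alcohol F11 with the silyl ether still in place. The (R)-catalyst is the first choice on the premise that the alkenyl arm acts as the larger group, and the antipode is at hand if the branched C10 arm dominates. HF·pyridine then removes the silyl group to give 21.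

## Further compounds

F1 | step 11 | 6-oxo analogue of 15 (cis-fused C1-hydroxy C6-keto ester, other centres as in 15) | O=C1CCC(C)=C[C@]2(O)[C@@H](C(C)C)[C@H](O[Si](C)(C)C(C)(C)C)C[C@]12C(=O)OCC[Si](C)(C)C
F2 | step 11 | 2-(trimethylsilyl)ethyl (2Z,9R,10S)-9-[(tert-butyldimethylsilyl)oxy]-3-methyl-1,6-dioxo-10-(propan-2-yl)cyclodec-2-ene-7-carboxylate (C7 epimers and enol) | O=C1/C=C(/C)CCC(=O)C(C(=O)OCC[Si](C)(C)C)C[C@@H](O[Si](C)(C)C(C)(C)C)[C@@H]1C(C)C
F3 | step 11 | 2-(trimethylsilyl)ethyl (2Z,6Z,9R,10S)-9-[(tert-butyldimethylsilyl)oxy]-3-methyl-1-oxo-10-(propan-2-yl)-6-(trifluoromethanesulfonyloxy)cyclodeca-2,6-diene-7-carboxylate | O=C1/C=C(/C)CC/C(OS(=O)(=O)C(F)(F)F)=C(/C(=O)OCC[Si](C)(C)C)C[C@@H](O[Si](C)(C)C(C)(C)C)[C@@H]1C(C)C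
F4 | step 7 | (Z)-3-iodo-2-methylprop-2-en-1-ol | OC/C(C)=C\I
F5 | step 7 | (Z)-3-bromo-1-iodo-2-methylprop-1-ene | BrC/C(C)=C\I
F6 | step 7 | (Z)-5-iodo-4-methylpent-4-enenitrile | N#CCC/C(C)=C\I
F7 | step 7 | (Z)-5-iodo-4-methylpent-4-enal | O=CCC/C(C)=C\I
F8 | step 7 | 2-(trimethylsilyl)ethyl (1S,3S,4R)-4-[(tert-butyldimethylsilyl)oxy]-1-[(1R,4Z)-1-hydroxy-5-iodo-4-methylpent-4-en-1-yl]-2-oxo-3-(propan-2-yl)cyclopentane-1-carboxylate | I/C=C(/C)CC[C@@H](O)[C@@]1(C(=O)OCC[Si](C)(C)C)C[C@@H](O[Si](C)(C)C(C)(C)C)[C@H](C(C)C)C1=O
F9 | step 7 | triethylsilyl ether of F8 | I/C=C(/C)CC[C@@H](O[Si](CC)(CC)CC)[C@@]1(C(=O)OCC[Si](C)(C)C)C[C@@H](O[Si](C)(C)C(C)(C)C)[C@H](C(C)C)C1=O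
F10 | step 5 | 2-(trimethylsilyl)ethyl (3S,4R)-1-bromo-4-[(tert-butyldimethylsilyl)oxy]-2-oxo-3-(propan-2-yl)cyclopentane-1-carboxylate (C1 epimers) | BrC1(C(=O)OCC[Si](C)(C)C)C[C@@H](O[Si](C)(C)C(C)(C)C)[C@H](C(C)C)C1=O
F11 | step 13 | 2-(trimethylsilyl)ethyl (1R,2Z,6E,9R,10R)-9-[(tert-butyldimethylsilyl)oxy]-1-hydroxy-3-methyl-10-(propan-2-yl)cyclodeca-2,6-diene-7-carboxylate | O[C@@H]1/C=C(/C)CC/C=C(/C(=O)OCC[Si](C)(C)C)C[C@@H](O[Si](C)(C)C(C)(C)C)[C@@H]1C(C)C
A1 | alternative 1 | thirteen-membered α-tributylstannyl diallyl ether (C1 stannane, ether oxygen between C1 and the 2-methylallyl carbon, C9 silyl ether, C7 CH2OPMB) | CCCC[Sn](CCCC)(CCCC)[C@H]1OC/C(C)=C/[C@H](O[Si](C)(C)C(C)(C)C)C/C(COCc2ccc(OC)cc2)=C\CC/C(C)=C\1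
A2 | alternative 1 | ten-membered C1 alcohol with C10 isopropenyl, C9 silyl ether and C7 CH2OPMB | O[C@@H]1/C=C(/C)CC/C=C(/COCc2ccc(OC)cc2)C[C@@H](O[Si](C)(C)C(C)(C)C)[C@@H]1C(C)=C
A3 | alternative 2 | open-chain C1 aldehyde with C9 PMB ether, C6=C7 silylethyl enoate and C4 alkylzinc iodide | O=C[C@@H](C(C)C)[C@H](OCc1ccc(OC)cc1)C/C(C(=O)OCC[Si](C)(C)C)=C\CC[Zn]I
A4 | alternative 2 | propyne | CC#C
A5 | alternative 2 | ten-membered C1 allylic alcohol with C9 PMB ether and C7 silylethyl ester | O[C@@H]1/C=C(/C)CC/C=C(/C(=O)OCC[Si](C)(C)C)C[C@@H](OCc2ccc(OC)cc2)[C@@H]1C(C)C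
A6 | alternative 3 | C7-alkylated 2-(trimethylsilyl)ethyl acetoacetate with C1 and C9 silyl ethers and a (Z)-allylic chloride at C4 (C7 epimers) | CC(=O)C(C(=O)OCC[Si](C)(C)C)C[C@@H](O[Si](C)(C)C(C)(C)C)[C@H](C(C)C)[C@H](O[Si](C)(C)C(C)(C)C)/C=C(/C)CCl
A7 | alternative 3 | ten-membered β-keto ester (C6 ketone, C7 silylethyl ester) with C1 and C9 silyl ethers | CC(C)(C)[Si](C)(C)O[C@@H]1/C=C(/C)CCC(=O)C(C(=O)OCC[Si](C)(C)C)C[C@@H](O[Si](C)(C)C(C)(C)C)[C@@H]1C(C)C
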